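**Strategy**

The 1,2-dioxane ring (O1–O2–C3–C4–C5–C6) bears oxygen on C3 and C6, so C4 and C5 are carbons of like polarity and C6 is tertiary and allylic to the C7=C8 alkene. Everything rests on cutting C4–C5 and O1–C6: butanal, as the radical cation of its chiral enamine, adds through C4 to the CH2 end of a 2-ethyl-1,3-diene that already carries the whole side chain, and the resulting allyl radical captures O2 at C6. One operation thus joins three simple components into the peroxy-hemiacetal of the ring; Horner–Wadsworth–Emmons olefination and hydroperoxide oxa-Michael closure then set C3.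

Key step: step 6

Assumption: the senses of induction follow the accepted models ((+)-MIB/Et2Zn adds ethyl to the Re face of the enal; the (2S,5S)-imidazolidinone radical cation is attacked on the Si face of C4); were either found reversed, the enantiomeric ligand or catalyst would be used.

**Route**

Step 1
Reactants: 1 (E)-pent-2-enal; 2 diethylzinc
Product: 3 (3R,4E)-hept-4-en-3-ol
Conditions: Et2Zn (1.5 equiv), (+)-MIB [(2R)-3-exo-morpholinoisoborneol, 4 mol%], hexane/toluene, 0 °C; aq NH4Cl
Reagents that add atoms: diethylzinc, CC[Zn]CC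
Why: Amino-alcohol-catalysed enantioselective dialkylzinc addition to an aldehyde, in which the (+)-MIB–zinc complex delivers ethyl to the Re face of the enal carbonyl and so sets the (3R) carbinol centre.

Step 2
Reactants: 3 (3R,4E)-hept-4-en-3-ol; 4 triethyl orthoacetate
Product: 5 ethyl (3R,4E)-3-ethylhept-4-enoate
Conditions: MeC(OEt)3 (5 equiv), EtCO2H (5 mol%), 140 °C, EtOH distilled off
Reagents that add atoms: triethyl orthoacetate, CC(OCC)(OCC)OCC
Why: Johnson–Claisen orthoester rearrangement through a chair transition state with the carbinol ethyl group equatorial, which transfers the (3R) carbinol chirality suprafacially to the new (3R) carbon centre (the later side-chain stereocentre) and gives the (E)-alkene.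

Step 3
Reactants: 5 ethyl (3R,4E)-3-ethylhept-4-enoate
Product: 6 (3R,4E)-3-ethylhept-4-enal
Conditions: i-Bu2AlH (1.05 equiv), CH2Cl2, −78 °C; aq KNaC4H4O6 (potassium sodium tartrate)
Reagents that add atoms: none
Why: Partial ester reduction with i-Bu2AlH, which stops at the aldehyde because the tetrahedral aluminium hemiacetal is stable at −78 °C, while the β-stereocentre and the alkene are not touched.

Step 4
Reactants: 6 (3R,4E)-3-ethylhept-4-enal; 7 dimethyl (1-diazo-2-oxopropyl)phosphonate
Product: 8 (4R,5E)-4-ethyloct-5-en-1-yne
Conditions: K2CO3 (2 equiv), MeOH, 0 °C to rt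
Reagents that add atoms: dimethyl (1-diazo-2-oxopropyl)phosphonate, COP(=O)(OC)C(=[N+]=[N-])C(C)=O
Why: Seyferth–Gilbert homologation with the Ohira–Bestmann reagent under mild carbonate conditions, safe here because the aldehyde has no α-stereocentre to epimerise.

Step 5
Reactants: 8 (4R,5E)-4-ethyloct-5-en-1-yne; 9 trimethylaluminium; 10 2-bromobut-1-ene
Product: 12 (3E,5R,7E)-5-ethyl-7-methyl-9-methylideneundeca-3,7-diene, via alkenylalane 11 (not isolated)
Conditions: AlMe3 (2 equiv), Cp2ZrCl2 (20 mol%), CH2Cl2, 0 °C to rt; then 2-bromobut-1-ene, ZnCl2 (1 equiv), Pd(PPh3)4 (5 mol%), THF, rt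
Reagents that add atoms: trimethylaluminium, C[Al](C)C; 2-bromobut-1-ene, C=C(Br)CC
Why: Negishi zirconium-catalysed methylalumination (syn carbometalation with aluminium on the terminal carbon, hence the (E)-trisubstituted alkenylalane) followed by Negishi cross-coupling with retention of alkene geometry, the internal (E)-alkene being inert to carbometalation.

Step 6
Reactants: 12 (3E,5R,7E)-5-ethyl-7-methyl-9-methylideneundeca-3,7-diene; 13 butanal; 14 dioxygen
Product: 16 (4R,6S)-4,6-diethyl-6-[(1E,4R,5E)-4-ethyl-2-methylocta-1,5-dien-1-yl]-1,2-dioxan-3-ol, via hydroperoxy aldehyde 15 (not isolated)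
Conditions: butanal (3 equiv), (2S,5S)-5-benzyl-2-tert-butyl-3-methylimidazolidin-4-one·CF3CO2H (20 mol%), [Fe(phen)3](PF6)3 (5 mol%), O2 (1 atm), H2O (2 equiv), DME, −10 °C, dark
Reagents that add atoms: butanal, CCCC=O; dioxygen, O=O
Why: Proposed new method: butanal and the imidazolidinone form an enamine that trivalent iron oxidises to a 3π-electron radical cation, which adds through C4 to the CH2 terminus of triene 12 (C4–C5) and leaves an iminium ion beside a tetra-alkyl allyl radical; O2 captures that radical at C6 (O–C6), the peroxyl radical is reduced by divalent iron or by a further enamine molecule so that a chain runs on catalytic iron, and the hydroperoxide 15 set free by hydrolysis adds to its own aldehyde carbon. The closest known reaction types are the organo-SOMO carbo-oxidation of olefins with aldehydes (enamine radical cation plus alkene, then C–O bond formation at the new radical site) and the Mn(OAc)3/O2 peroxycyclisation of 1,3-dicarbonyl compounds with alkenes to 1,2-dioxan-3-ols; the step merges them by letting O2 act as both oxidant and peroxide source. The 1,2-dioxane ring closes by 6-exo-trig addition of the hydroperoxide oxygen to the C3 carbonyl (or iminium) carbon. C4 is set by the catalyst, whose benzyl and tert-butyl groups shield one face of the (E)-radical cation so that the diene adds to the Si face (4R); C3 is a hemiacetal centre that is erased in step 7; C6 arises when O2 meets an acyclic allyl radical and has no reliable controlling element (at most weak 1,3-induction from C4), so both C6 epimers must be expected and are separated after step 7. The step needs attack at the CH2 terminus, secured by the tertiary allyl radical formed only there, oxidation of the enamine and not of the triene, secured by the lower oxidation potential of the enamine, and peroxide at C6 and not C8, favoured because only the C6 hydroperoxide is drained into the six-membered hemiacetal while the C8 isomer can return by the Schenck allylic hydroperoxide shift.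

Step 7
Reactants: 16 (4R,6S)-4,6-diethyl-6-[(1E,4R,5E)-4-ethyl-2-methylocta-1,5-dien-1-yl]-1,2-dioxan-3-ol; 17 trimethyl phosphonoacetate
Product: 19 methyl 2-[(3S,4R,6S)-4,6-diethyl-6-[(1E,4R,5E)-4-ethyl-2-methylocta-1,5-dien-1-yl]-1,2-dioxan-3-yl]acetate, via hydroperoxy enoate 18 (not isolated)
Conditions: (MeO)2P(O)CH2CO2Me, LiCl, i-Pr2NEt, MeCN, 0 °C to rt; then Et2NH, CF3CH2OH, rt; chromatographic removal of the C6 epimer
Reagents that add atoms: trimethyl phosphonoacetate, COC(=O)CP(=O)(OC)OC
Why: Horner–Wadsworth–Emmons olefination of the aldehyde released by ring-chain tautomerism of the peroxy-hemiacetal gives the (E)-enoate, and the tertiary hydroperoxide then closes by reversible 6-exo-trig oxa-Michael addition through a chair with the C4 ethyl group and the new CH2CO2Me group both equatorial, which sets (3S) trans to C4 under thermodynamic control.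

**Compound list**

1 | (E)-pent-2-enal | CC/C=C/C=O | starting material
2 | diethylzinc | CC[Zn]CC | starting material
3 | (3R,4E)-hept-4-en-3-ol | CC[C@@H](O)/C=C/CC | intermediate
4 | triethyl orthoacetate | CC(OCC)(OCC)OCC | starting material
5 | ethyl (3R,4E)-3-ethylhept-4-enoate | CCOC(=O)C[C@@H](CC)/C=C/CC | intermediate
6 | (3R,4E)-3-ethylhept-4-enal | O=CC[C@@H](CC)/C=C/CC | intermediate
7 | dimethyl (1-diazo-2-oxopropyl)phosphonate | COP(=O)(OC)C(=[N+]=[N-])C(C)=O | starting material
8 | (4R,5E)-4-ethyloct-5-en-1-yne | C#CC[C@@H](CC)/C=C/CC | intermediate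
9 | trimethylaluminium | C[Al](C)C | starting material
10 | 2-bromobut-1-ene | C=C(Br)CC | starting material
11 | dimethyl[(1E,4R,5E)-4-ethyl-2-methylocta-1,5-dien-1-yl]alumane | C[Al](C)/C=C(C)/C[C@@H](CC)/C=C/CC | intermediate (not isolated)
12 | (3E,5R,7E)-5-ethyl-7-methyl-9-methylideneundeca-3,7-diene | C=C(CC)/C=C(C)/C[C@@H](CC)/C=C/CC | intermediate
13 | butanal | CCCC=O | starting material
14 | dioxygen | O=O | starting material
15 | (2R,4S,5E,8R,9E)-2,4,8-triethyl-4-hydroperoxy-6-methyldodeca-5,9-dienal | CC/C=C/[C@H](CC)C/C(C)=C/[C@](OO)(CC)C[C@@H](CC)C=O | intermediate (not isolated)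
16 | (4R,6S)-4,6-diethyl-6-[(1E,4R,5E)-4-ethyl-2-methylocta-1,5-dien-1-yl]-1,2-dioxan-3-ol (both C3 anomers) | CC/C=C/[C@H](CC)C/C(C)=C/[C@]1(CC)C[C@@H](CC)C(O)OO1 | intermediate
17 | trimethyl phosphonoacetate | COC(=O)CP(=O)(OC)OC | starting material
18 | methyl (2E,4R,6S,7E,10R,11E)-4,6,10-triethyl-6-hydroperoxy-8-methyltetradeca-2,7,11-trienoate | CC/C=C/[C@H](CC)C/C(C)=C/[C@](OO)(CC)C[C@@H](CC)/C=C/C(=O)OC | intermediate (not isolated)
19 | methyl 2-[(3S,4R,6S)-4,6-diethyl-6-[(1E,4R,5E)-4-ethyl-2-methylocta-1,5-dien-1-yl]-1,2-dioxan-3-yl]acetate | CC/C=C/[C@H](CC)C/C(C)=C/[C@]1(CC)C[C@@H](CC)[C@H](CC(=O)OC)OO1 | target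

**Step count**

Total steps: 7. Longest linear sequence: 7 steps (1 to 19).

**Steps most likely to fail**

1. Step 6 (proposed new method).
 - What may go wrong: O2 may trap or oxidise the enamine radical cation before it meets the hindered, twisted diene, so that butanal is merely oxygenated at its α-carbon. The allyl radical may take up O2 at C8. The chain may die by hydrogen abstraction from the allylic positions of the triene. Nothing steers the face of C6.
 - Fallback (known chemistry only, from butanal 13 and alkyne 8, rejoining at 16): butanal 13 is coupled with 2-(trimethylsilyloxy)but-1-ene by the established organo-SOMO α-enolation [(2S,5S)-imidazolidinone·CF3CO2H, (NH4)2Ce(NO3)6, DME, −20 °C] to (2R)-2-ethyl-4-oxohexanal F1. Its aldehyde is masked selectively [HC(OMe)3, pyridinium p-toluenesulfonate, MeOH, 0 °C] as (5R)-5-(dimethoxymethyl)heptan-3-one F2. Alkyne 8 is converted by zirconium-catalysed methylalumination and iodinolysis (AlMe3, Cp2ZrCl2; I2) into (1E,4R,5E)-4-ethyl-1-iodo-2-methylocta-1,5-diene F3. The alkenyllithium from F3 (t-BuLi, Et2O, −78 °C; CeCl3) adds to ketone F2 to give the tertiary allylic alcohol (2R,5E,8R,9E)-2,4,8-triethyl-1,1-dimethoxy-6-methyldodeca-5,9-dien-4-ol F4 as both carbinol epimers. Acid-catalysed perhydrolysis (50% H2O2, catalytic H2SO4, Et2O, 0 °C) then replaces the tertiary allylic hydroxyl by OOH through the allyl cation and unmasks the aldehyde. The hydroperoxy aldehyde closes to 16 (both C6 epimers, as in the main route), because only the C6 hydroperoxide can form the six-membered hemiacetal.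

2. Step 7.
 - What may go wrong: base may fragment the peroxy-hemiacetal (Kornblum–DeLaMare-type loss of the C3 hydrogen) or epimerise C4 before the olefination takes place. The enolate formed in the oxa-Michael addition may attack the O–O bond (Weitz–Scheffer-type oxygen transfer) instead of being protonated.
 - Fallback (from 16, rejoining at 19): 16 is acetylated (Ac2O, pyridine, 0 °C) to (4R,6S)-4,6-diethyl-6-[(1E,4R,5E)-4-ethyl-2-methylocta-1,5-dien-1-yl]-1,2-dioxan-3-yl acetate F5. F5 is ionised at −78 °C (Me3SiOSO2CF3, CH2Cl2) to the cyclic peroxycarbenium ion and captured by 1-methoxy-1-(trimethylsilyloxy)ethene, a Lewis-acid substitution of a cyclic peroxy-acetal by a silyl ketene acetal. The C3 epimers of 19 are then equilibrated to the 3,4-trans isomer by reversible retro-oxa-Michael/oxa-Michael reaction (Et2NH, CF3CH2OH).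

3. Step 5.
 - What may go wrong: slow transmetalation of the hindered alkenylalane and slow oxidative addition of the 1,1-disubstituted bromide let protodealumination and homocoupling compete. The twisted diene may isomerise on palladium.
 - Fallback (from 8, rejoining at 12): the alkenylalane from methylalumination of 8 is acylated with propanoyl chloride (Pd(PPh3)4 cat., THF) to (4E,7R,8E)-7-ethyl-5-methylundeca-4,8-dien-3-one F6. Wittig methylenation of its carbonyl group (Ph3P=CH2, THF, 0 °C) gives 12, so that the C=CH2 bond is made by olefination instead of an sp2–sp2 coupling.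

Further compounds
F1 | step 6 | (2R)-2-ethyl-4-oxohexanal | O=C[C@H](CC)CC(=O)CC
F2 | step 6 | (5R)-5-(dimethoxymethyl)heptan-3-one | CCC(=O)C[C@@H](CC)C(OC)OC
F3 | step 6 | (1E,4R,5E)-4-ethyl-1-iodo-2-methylocta-1,5-diene | I/C=C(C)/C[C@@H](CC)/C=C/CC
F4 | step 6 | (2R,5E,8R,9E)-2,4,8-triethyl-1,1-dimethoxy-6-methyldodeca-5,9-dien-4-ol (both C4 epimers) | CC/C=C/[C@H](CC)C/C(C)=C/C(O)(CC)C[C@@H](CC)C(OC)OC
F5 | step 7 | (4R,6S)-4,6-diethyl-6-[(1E,4R,5E)-4-ethyl-2-methylocta-1,5-dien-1-yl]-1,2-dioxan-3-yl acetate (both C3 epimers) | CC/C=C/[C@H](CC)C/C(C)=C/[C@]1(CC)C[C@@H](CC)C(OC(C)=O)OO1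
F6 | step 5 | (4E,7R,8E)-7-ethyl-5-methylundeca-4,8-dien-3-one | CCC(=O)/C=C(C)/C[C@@H](CC)/C=C/CC
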